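**Plan** (labdane numbering: ring A = C1–C5 and C10, ring B = C5–C10, chain C11–C16, butenolide on C16)
1. Cuts: butenolide back to a 3-furyl group; C12–C13 (sp3–sp2 Suzuki–Miyaura); C9–C11 (Stille); then ring A is opened at C1=C2 (Wittig) and at C3–C4 (radical Giese addition), which leaves ring B as a C10-dialkylated (R)-carvone.
2. Forward: ring B is carvone; C10 is made quaternary by two α′-alkylations (CH3, then CH2OH oxidised to CHO); ring A is annulated in one flask; hydrogenation, enol triflation and vinylation give the decalin diene; the furyl bromoenoate fragment is joined; the furan becomes the butenolide last.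
3. Enabling feature: ring A carries no functional group, but its C1–C2 bond lies between the quaternary C10 and the gem-dimethyl carbon C4. A formyl group on C10 (C1) and an isopropenyl group on C5 (C4 with both methyls), trans on ring B, can be bridged by the two carbons of a vinylphosphonium ion (C3, C2): radical addition at C4, ylide olefination at C1.
4. Stereochemistry: C5 is the carvone stereocentre; C10 is set by enolate attack anti to the isopropenyl group, which fixes the trans ring fusion; C16 comes from an (R)-BINOL/Ti(Oi-Pr)4-catalysed allylation; the C13=C14 geometry comes from a trifluoroethyl-phosphonate olefination followed by a stereoretentive coupling.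

Key step: step 4

Remark: ethyl bromo[bis(2,2,2-trifluoroethoxy)phosphoryl]acetate (step 11) is treated as an available reagent; otherwise it is made by the known bromination of the commercial ethyl bis(2,2,2-trifluoroethyl)phosphonoacetate.

**Step 1**
Reactants: 1 (R)-carvone, (5R)-2-methyl-5-(prop-1-en-2-yl)cyclohex-2-en-1-one
Product: 3 (5R,6S)-2,6-dimethyl-5-(prop-1-en-2-yl)cyclohex-2-en-1-one, via lithium dienolate 2 (not isolated)
Conditions: LiN(i-Pr)2, THF, −78 °C; MeI, −78 → 0 °C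
Reagents that add atoms: iodomethane, CI
Why: Kinetic α′-deprotonation of the enone gives the cross-conjugated dienolate 2, and its C-methylation (enolate alkylation) installs the future angular methyl on C10; the C6 configuration (trans epimer expected as the major one) is erased again in step 2.

**Step 2**
Reactants: 3 (5R,6S)-2,6-dimethyl-5-(prop-1-en-2-yl)cyclohex-2-en-1-one
Product: 5 (5S,6R)-6-(hydroxymethyl)-2,6-dimethyl-5-(prop-1-en-2-yl)cyclohex-2-en-1-one, via lithium enolate 4 (not isolated)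
Conditions: LiN(i-Pr)2, THF, −78 → −40 °C; HCHO (g), −78 °C; AcOH, −78 °C
Reagents that add atoms: formaldehyde, C=O
Why: Aldol-type hydroxymethylation of the planar enolate 4 should occur on the face opposite the neighbouring isopropenyl group, so that CH2OH (C1) ends trans and the methyl cis to the C5 substituent, which is the relative configuration of the trans-decalin.

**Step 3**
Reactants: 5 (5S,6R)-6-(hydroxymethyl)-2,6-dimethyl-5-(prop-1-en-2-yl)cyclohex-2-en-1-one
Product: 6 (1R,6S)-1,3-dimethyl-2-oxo-6-(prop-1-en-2-yl)cyclohex-3-ene-1-carbaldehyde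
Conditions: Dess–Martin periodinane, CH2Cl2, 0 → 23 °C
Reagents that add atoms: none
Why: Dess–Martin oxidation converts the neopentyl primary alcohol into the non-enolisable aldehyde under neutral conditions that avoid retro-aldol loss of the one-carbon unit.

**Step 4**
Reactants: 6 (1R,6S)-1,3-dimethyl-2-oxo-6-(prop-1-en-2-yl)cyclohex-3-ene-1-carbaldehyde
Product: 9 (4aS,8aS)-2,5,5,8a-tetramethyl-4a,5,6,8a-tetrahydronaphthalen-1(4H)-one, via phosphonium salt 7 (not isolated), via phosphorus ylide 8 (not isolated)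
Conditions: vinyltriphenylphosphonium bromide, Fe(acac)3 (cat.), PhSiH2(Oi-Pr), i-PrOH/CH2Cl2, 23 °C; concentrate; KN(SiMe3)2, THF, −78 → 23 °C
Reagents that add atoms: vinyltriphenylphosphonium bromide, C=C[P+](c1ccccc1)(c1ccccc1)c1ccccc1.[Br-]
Why: Proposed new method: an iron hydride formed from Fe(acac)3 and the silane should transfer a hydrogen atom to the 1,1-disubstituted isopropenyl alkene (Markovnikov), and the nucleophilic tertiary C4 radical should add to the cationic vinylphosphonium acceptor (polarity-matched Giese step) to give, after reduction by divalent iron and protonation, phosphonium salt 7, which KN(SiMe3)2 converts into ylide 8 for an intramolecular Wittig olefination of the C1 aldehyde. The closest known reaction types are the iron-hydride HAT reductive coupling of unactivated alkenes with electron-poor alkenes, HAT-initiated radical-polar crossover annulations of unsaturated aldehydes, radical additions to vinylphosphonium salts that end in a Wittig olefination, and the classical annulations of vinylphosphonium salts; new here are the vinylphosphonium ion as acceptor under HAT conditions and the ring-closing termination. Ring A is closed in the 6-exo-trig mode (ylide carbon C2 onto the formyl carbon C1 through a fused oxaphosphetane), which forms the C1–C2 bond as a cis alkene. No stereocentre is created: C4 becomes a non-stereogenic gem-dimethyl carbon, C1 and C2 are sp2, and the trans ring fusion follows from the C5 and C10 centres already present in 6, whose equatorial arms are gauche and within reach. The step needs chemoselectivity: HAT should favour the electron-rich isopropenyl group over the enone alkene, the unhindered cationic acceptor should outcompete the internal trisubstituted enone for the tertiary radical, and the ylide should choose the aldehyde because olefination of the C9 ketone would give a bridgehead alkene.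

**Step 5**
Reactants: 9 (4aS,8aS)-2,5,5,8a-tetramethyl-4a,5,6,8a-tetrahydronaphthalen-1(4H)-one
Product: 10 (4aS,8aS)-2,5,5,8a-tetramethyl-3,4,4a,5,6,7,8,8a-octahydronaphthalen-1(2H)-one (C2 epimers)
Conditions: H2 (1 atm), Pd/C, EtOAc, 23 °C
Reagents that add atoms: none
Why: Heterogeneous hydrogenation should saturate the cis-disubstituted ring A alkene (C1=C2) and the enone alkene while leaving the hindered ketone; the new C8 stereocentre is inconsequential because C8 becomes sp2 in step 6.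

**Step 6**
Reactants: 10 (4aS,8aS)-2,5,5,8a-tetramethyl-3,4,4a,5,6,7,8,8a-octahydronaphthalen-1(2H)-one
Product: 12 (4aS,8aS)-2,5,5,8a-tetramethyl-3,4,4a,5,6,7,8,8a-octahydronaphthalen-1-yl trifluoromethanesulfonate, via potassium enolate 11 (not isolated)
Conditions: KN(SiMe3)2, THF, −78 → 0 °C; PhNTf2, −78 → 23 °C
Reagents that add atoms: N-phenylbis(trifluoromethanesulfonimide), O=S(=O)(N(c1ccccc1)S(=O)(=O)C(F)(F)F)C(F)(F)F
Why: C10 is quaternary, so enolisation can only occur towards C8, and O-triflation of enolate 11 (enol triflate formation) should give a single tetrasubstituted C8=C9 enol triflate.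

**Step 7**
Reactants: 12 (4aS,8aS)-2,5,5,8a-tetramethyl-3,4,4a,5,6,7,8,8a-octahydronaphthalen-1-yl trifluoromethanesulfonate
Product: 13 (4aS,8aS)-5-ethenyl-1,1,4a,6-tetramethyl-1,2,3,4,4a,7,8,8a-octahydronaphthalene
Conditions: Bu3SnCH=CH2, Pd(PPh3)4 (cat.), LiCl, THF, 65 °C
Reagents that add atoms: tributyl(vinyl)stannane, C=C[Sn](CCCC)(CCCC)CCCC
Why: Stille coupling of the enol triflate with the vinylstannane (chloride-assisted transmetalation) forms the C9–C11 bond and keeps the alkene at C8=C9, a coupling type known for 2,6,6-trimethylcyclohexenyl triflates.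

**Step 8**
Reactants: 14 furan-3-carbaldehyde
Product: 15 (R)-1-(furan-3-yl)but-3-en-1-ol
Conditions: Bu3SnCH2CH=CH2, (R)-BINOL (cat.), Ti(Oi-Pr)4 (cat.), 4 Å MS, CH2Cl2, −20 °C
Reagents that add atoms: allyltributylstannane, C=CC[Sn](CCCC)(CCCC)CCCC
Why: Keck asymmetric allylation: the (R)-BINOL–titanium Lewis acid should direct allyl transfer to the re face of the aldehyde, which sets the carbinol centre (C16) as R.

**Step 9**
Reactants: 15 (R)-1-(furan-3-yl)but-3-en-1-ol
Product: 16 (R)-tert-butyl{[1-(furan-3-yl)but-3-en-1-yl]oxy}dimethylsilane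
Conditions: TBSCl, imidazole, DMF, 23 °C
Reagents that add atoms: tert-butyl(chloro)dimethylsilane, CC(C)(C)[Si](C)(C)Cl
Why: Silylation protects the secondary alcohol against retro-aldol cleavage and β-elimination in the carbonyl chemistry that follows.

**Step 10**
Reactants: 16 (R)-tert-butyl{[1-(furan-3-yl)but-3-en-1-yl]oxy}dimethylsilane
Product: 18 (R)-3-[(tert-butyldimethylsilyl)oxy]-3-(furan-3-yl)propanal, via diol 17 (not isolated)
Conditions: OsO4 (cat.), NaIO4, 2,6-lutidine, dioxane/H2O, 23 °C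
Reagents that add atoms: osmium tetroxide, O=[Os](=O)(=O)=O (oxygen carrier); sodium periodate, [Na+].[O-]I(=O)(=O)=O (terminal oxygen source)
Why: Lemieux–Johnson cleavage: the terminal alkene should be dihydroxylated faster than the furan, and periodate cleaves diol 17 to the aldehyde while 2,6-lutidine suppresses over-oxidation.

**Step 11**
Reactants: 18 (R)-3-[(tert-butyldimethylsilyl)oxy]-3-(furan-3-yl)propanal
Product: 19 ethyl (2E,5R)-2-bromo-5-[(tert-butyldimethylsilyl)oxy]-5-(furan-3-yl)pent-2-enoate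
Conditions: (CF3CH2O)2P(O)CHBrCO2Et, t-BuOK, 18-crown-6, THF, −78 °C
Reagents that add atoms: ethyl 2-[bis(2,2,2-trifluoroethoxy)phosphoryl]-2-bromoacetate, CCOC(=O)C(Br)P(=O)(OCC(F)(F)F)OCC(F)(F)F
Why: Horner–Wadsworth–Emmons olefination with the bis(trifluoroethyl) phosphonate (Still–Gennari-type kinetic control) should place the ester cis to the chain, giving the (E)-α-bromo enoate that fixes the later C13=C14 geometry.

**Step 12**
Reactants: 13 (4aS,8aS)-5-ethenyl-1,1,4a,6-tetramethyl-1,2,3,4,4a,7,8,8a-octahydronaphthalene; 19 ethyl (2E,5R)-2-bromo-5-[(tert-butyldimethylsilyl)oxy]-5-(furan-3-yl)pent-2-enoate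
Product: 21 ethyl (2Z,5R)-5-[(tert-butyldimethylsilyl)oxy]-5-(furan-3-yl)-2-{2-[(4aS,8aS)-2,5,5,8a-tetramethyl-3,4,4a,5,6,7,8,8a-octahydronaphthalen-1-yl]ethyl}pent-2-enoate, via alkylborane 20 (not isolated)
Conditions: 13, 9-BBN, THF, 0 → 23 °C; then 19, Pd(dppf)Cl2 (cat.), AsPh3, Cs2CO3, DMF/H2O, 23 °C
Reagents that add atoms: none
Why: 9-BBN should hydroborate only the terminal vinyl carbon (the tetrasubstituted ring alkene is inert), and the B-alkyl Suzuki–Miyaura coupling of borane 20 with the vinyl bromide proceeds with retention, so that C12 is joined to C13 trans to C15.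

**Step 13**
Reactants: 21 (the coupled ethyl ester)
Product: 22 (2Z,5R)-5-[(tert-butyldimethylsilyl)oxy]-5-(furan-3-yl)-2-{2-[(4aS,8aS)-2,5,5,8a-tetramethyl-3,4,4a,5,6,7,8,8a-octahydronaphthalen-1-yl]ethyl}pent-2-en-1-ol
Conditions: i-Bu2AlH, CH2Cl2, −78 °C; aqueous work-up
Reagents that add atoms: none
Why: 1,2-Reduction of the conjugated ester by i-Bu2AlH gives the allylic alcohol without touching the alkene geometry, the silyl ether or the furan.

**Step 14**
Reactants: 22 (the silyl-protected allylic alcohol)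
Product: 23 (2Z,5R)-5-(furan-3-yl)-2-{2-[(4aS,8aS)-2,5,5,8a-tetramethyl-3,4,4a,5,6,7,8,8a-octahydronaphthalen-1-yl]ethyl}pent-2-ene-1,5-diol
Conditions: Bu4NF, THF, 0 → 23 °C
Reagents that add atoms: none
Why: Fluoride-induced desilylation frees the C16 hydroxyl before the base-sensitive butenolide exists.

**Step 15**
Reactants: 23 (the furyl diol)
Product: 25 5-hydroxy-4-{(1R,3Z)-1-hydroxy-4-(hydroxymethyl)-6-[(4aS,8aS)-2,5,5,8a-tetramethyl-3,4,4a,5,6,7,8,8a-octahydronaphthalen-1-yl]hex-3-en-1-yl}furan-2(5H)-one (C5 epimers), via furan endoperoxide 24 (not isolated)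
Conditions: O2, hν, tetraphenylporphyrin (cat.), i-Pr2NEt, CH2Cl2, −78 °C
Reagents that add atoms: dioxygen, O=O
Why: Singlet oxygen adds [4+2] to the furan to give endoperoxide 24, and the hindered amine removes the less hindered bridgehead proton (Kornblum–DeLaMare fragmentation) so that the hydroxyl-bearing carbon ends next to the substituted carbon; at −78 °C the furan should react faster than the two alkenes react in ene reactions.

**Step 16**
Reactants: 25 (the hydroxybutenolide)
Product: 27 4-{(1R,3Z)-1-hydroxy-4-(hydroxymethyl)-6-[(4aS,8aS)-2,5,5,8a-tetramethyl-3,4,4a,5,6,7,8,8a-octahydronaphthalen-1-yl]hex-3-en-1-yl}furan-2(5H)-one, via hydroxy acid 26 (not isolated)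
Conditions: NaBH4, EtOH, 0 °C; then aq. HCl (pH 2), 23 °C
Reagents that add atoms: none
Why: NaBH4 reduces the ring-opened aldehyde form of the hydroxybutenolide, and acidification lactonises hydroxy acid 26 through the primary alcohol held cis to the carboxyl group, which gives the 4-substituted furan-2(5H)-one of the target.

**Compound list**
1 | (R)-carvone, (5R)-2-methyl-5-(prop-1-en-2-yl)cyclohex-2-en-1-one | O=C1C(C)=CC[C@@H](C(C)=C)C1 | starting material
2 | lithium (3R)-6-methyl-3-(prop-1-en-2-yl)cyclohexa-1,5-dien-1-olate | [Li+].[O-]C1=C[C@H](C(C)=C)CC=C1C | intermediate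
3 | (5R,6S)-2,6-dimethyl-5-(prop-1-en-2-yl)cyclohex-2-en-1-one | O=C1C(C)=CC[C@@H](C(C)=C)[C@@H]1C | intermediate
4 | lithium (3S)-2,6-dimethyl-3-(prop-1-en-2-yl)cyclohexa-1,5-dien-1-olate | [Li+].[O-]C1=C(C)[C@H](C(C)=C)CC=C1C | intermediate
5 | (5S,6R)-6-(hydroxymethyl)-2,6-dimethyl-5-(prop-1-en-2-yl)cyclohex-2-en-1-one | O=C1C(C)=CC[C@@H](C(C)=C)[C@]1(C)CO | intermediate
6 | (1R,6S)-1,3-dimethyl-2-oxo-6-(prop-1-en-2-yl)cyclohex-3-ene-1-carbaldehyde | O=C1C(C)=CC[C@@H](C(C)=C)[C@]1(C)C=O | intermediate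
7 | {3-[(1S,2R)-2-formyl-2,4-dimethyl-3-oxocyclohex-4-en-1-yl]-3-methylbutyl}triphenylphosphonium bromide | O=C1C(C)=CC[C@@H](C(C)(C)CC[P+](c2ccccc2)(c2ccccc2)c2ccccc2)[C@]1(C)C=O.[Br-] | intermediate
8 | (1R,6S)-1,3-dimethyl-6-[2-methyl-4-(triphenyl-λ5-phosphanylidene)butan-2-yl]-2-oxocyclohex-3-ene-1-carbaldehyde | O=C1C(C)=CC[C@@H](C(C)(C)CC=P(c2ccccc2)(c2ccccc2)c2ccccc2)[C@]1(C)C=O | intermediate
9 | (4aS,8aS)-2,5,5,8a-tetramethyl-4a,5,6,8a-tetrahydronaphthalen-1(4H)-one | O=C1C(C)=CC[C@@H]2[C@]1(C)C=CCC2(C)C | intermediate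
10 | (4aS,8aS)-2,5,5,8a-tetramethyl-3,4,4a,5,6,7,8,8a-octahydronaphthalen-1(2H)-one (C2 epimers) | O=C1C(C)CC[C@@H]2[C@]1(C)CCCC2(C)C | intermediate
11 | potassium (4aS,8aS)-2,5,5,8a-tetramethyl-3,4,4a,5,6,7,8,8a-octahydronaphthalen-1-olate | [K+].[O-]C1=C(C)CC[C@@H]2[C@]1(C)CCCC2(C)C | intermediate
12 | (4aS,8aS)-2,5,5,8a-tetramethyl-3,4,4a,5,6,7,8,8a-octahydronaphthalen-1-yl trifluoromethanesulfonate | O=S(=O)(OC1=C(C)CC[C@@H]2[C@]1(C)CCCC2(C)C)C(F)(F)F | intermediate
13 | (4aS,8aS)-5-ethenyl-1,1,4a,6-tetramethyl-1,2,3,4,4a,7,8,8a-octahydronaphthalene | C=CC1=C(C)CC[C@@H]2[C@]1(C)CCCC2(C)C | intermediate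
14 | furan-3-carbaldehyde | O=Cc1ccoc1 | starting material
15 | (R)-1-(furan-3-yl)but-3-en-1-ol | C=CC[C@@H](O)c1ccoc1 | intermediate
16 | (R)-tert-butyl{[1-(furan-3-yl)but-3-en-1-yl]oxy}dimethylsilane | C=CC[C@@H](O[Si](C)(C)C(C)(C)C)c1ccoc1 | intermediate
17 | (4R)-4-[(tert-butyldimethylsilyl)oxy]-4-(furan-3-yl)butane-1,2-diol (C2 epimers) | OCC(O)C[C@@H](O[Si](C)(C)C(C)(C)C)c1ccoc1 | intermediate
18 | (R)-3-[(tert-butyldimethylsilyl)oxy]-3-(furan-3-yl)propanal | O=CC[C@@H](O[Si](C)(C)C(C)(C)C)c1ccoc1 | intermediate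
19 | ethyl (2E,5R)-2-bromo-5-[(tert-butyldimethylsilyl)oxy]-5-(furan-3-yl)pent-2-enoate | CCOC(=O)/C(Br)=C\C[C@@H](O[Si](C)(C)C(C)(C)C)c1ccoc1 | intermediate
20 | 9-{2-[(4aS,8aS)-2,5,5,8a-tetramethyl-3,4,4a,5,6,7,8,8a-octahydronaphthalen-1-yl]ethyl}-9-borabicyclo[3.3.1]nonane | CC1=C(CCB2C3CCCC2CCC3)[C@@]2(C)CCCC(C)(C)[C@@H]2CC1 | intermediate
21 | ethyl (2Z,5R)-5-[(tert-butyldimethylsilyl)oxy]-5-(furan-3-yl)-2-{2-[(4aS,8aS)-2,5,5,8a-tetramethyl-3,4,4a,5,6,7,8,8a-octahydronaphthalen-1-yl]ethyl}pent-2-enoate | CC1=C(CC/C(=C/C[C@@H](O[Si](C)(C)C(C)(C)C)c2ccoc2)C(=O)OCC)[C@@]2(C)CCCC(C)(C)[C@@H]2CC1 | intermediate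
22 | (2Z,5R)-5-[(tert-butyldimethylsilyl)oxy]-5-(furan-3-yl)-2-{2-[(4aS,8aS)-2,5,5,8a-tetramethyl-3,4,4a,5,6,7,8,8a-octahydronaphthalen-1-yl]ethyl}pent-2-en-1-ol | CC1=C(CC/C(=C/C[C@@H](O[Si](C)(C)C(C)(C)C)c2ccoc2)CO)[C@@]2(C)CCCC(C)(C)[C@@H]2CC1 | intermediate
23 | (2Z,5R)-5-(furan-3-yl)-2-{2-[(4aS,8aS)-2,5,5,8a-tetramethyl-3,4,4a,5,6,7,8,8a-octahydronaphthalen-1-yl]ethyl}pent-2-ene-1,5-diol | CC1=C(CC/C(=C/C[C@@H](O)c2ccoc2)CO)[C@@]2(C)CCCC(C)(C)[C@@H]2CC1 | intermediate
24 | (2Z,5R)-2-{2-[(4aS,8aS)-2,5,5,8a-tetramethyl-3,4,4a,5,6,7,8,8a-octahydronaphthalen-1-yl]ethyl}-5-(2,3,7-trioxabicyclo[2.2.1]hept-5-en-5-yl)pent-2-ene-1,5-diol | CC1=C(CC/C(=C/C[C@@H](O)C2=CC3OOC2O3)CO)[C@@]2(C)CCCC(C)(C)[C@@H]2CC1 | intermediate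
25 | 5-hydroxy-4-{(1R,3Z)-1-hydroxy-4-(hydroxymethyl)-6-[(4aS,8aS)-2,5,5,8a-tetramethyl-3,4,4a,5,6,7,8,8a-octahydronaphthalen-1-yl]hex-3-en-1-yl}furan-2(5H)-one (C5 epimers) | CC1=C(CC/C(=C/C[C@@H](O)C2=CC(=O)OC2O)CO)[C@@]2(C)CCCC(C)(C)[C@@H]2CC1 | intermediate
26 | (2E,4R,6Z)-4-hydroxy-3,7-bis(hydroxymethyl)-9-[(4aS,8aS)-2,5,5,8a-tetramethyl-3,4,4a,5,6,7,8,8a-octahydronaphthalen-1-yl]nona-2,6-dienoic acid | CC1=C(CC/C(=C/C[C@@H](O)/C(CO)=C/C(=O)O)CO)[C@@]2(C)CCCC(C)(C)[C@@H]2CC1 | intermediate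
27 | 4-{(1R,3Z)-1-hydroxy-4-(hydroxymethyl)-6-[(4aS,8aS)-2,5,5,8a-tetramethyl-3,4,4a,5,6,7,8,8a-octahydronaphthalen-1-yl]hex-3-en-1-yl}furan-2(5H)-one | CC1=C(CC/C(=C/C[C@@H](O)C2=CC(=O)OC2)CO)[C@@]2(C)CCCC(C)(C)[C@@H]2CC1 | target

**Step count and risks**
Total: 16 steps. Longest linear sequence: 12 steps (steps 1–7 and 12–16 from 1); the side-chain fragment takes steps 8–11.

1. Step 4 (proposed new method). What may go wrong: conjugate addition of hydride or alcohol to the vinylphosphonium ion, retro-Claisen loss of the formyl group, or inefficient reduction of the phosphonio radical, so that the phosphonium salt does not form cleanly. Fallback with known reactions, closing ring A by olefin metathesis instead; it sets out from 6. Wittig methylenation of the aldehyde (Ph3P=CH2, THF, 0 °C) would give (5S,6S)-6-ethenyl-2,6-dimethyl-5-(prop-1-en-2-yl)cyclohex-2-en-1-one F1. Markovnikov hydrobromination of the isopropenyl group (HBr, AcOH, 0 °C) would give (5R,6S)-5-(2-bromopropan-2-yl)-6-ethenyl-2,6-dimethylcyclohex-2-en-1-one F2. Keck radical allylation (Bu3SnCH2CH=CH2, AIBN, benzene, 80 °C) would give (5S,6S)-6-ethenyl-2,6-dimethyl-5-(2-methylpent-4-en-2-yl)cyclohex-2-en-1-one F3. Ring-closing metathesis (second-generation Grubbs catalyst, CH2Cl2, 40 °C) between the C10 vinyl group and the allyl terminus then forms C1=C2 and comes back to the route at 9.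

2. Step 15. What may go wrong: poor chemoselectivity, with ene reactions of singlet oxygen at the tetrasubstituted C8=C9 and trisubstituted C13=C14 alkenes competing with the furan cycloaddition. Fallback: the butenolide is made on the small fragment before the fragment union, so that singlet oxygen never meets these alkenes; it sets out from 19. i-Bu2AlH would give (2E,5R)-2-bromo-5-[(tert-butyldimethylsilyl)oxy]-5-(furan-3-yl)pent-2-en-1-ol F4. Photooxygenation as in step 15 would give 4-{(1R,3E)-4-bromo-1-[(tert-butyldimethylsilyl)oxy]-5-hydroxypent-3-en-1-yl}-5-hydroxyfuran-2(5H)-one F5. NaBH4 and then acid would give 4-{(1R,3E)-4-bromo-1-[(tert-butyldimethylsilyl)oxy]-5-hydroxypent-3-en-1-yl}furan-2(5H)-one F6. B-alkyl Suzuki–Miyaura coupling of F6 with alkylborane 20 under the conditions of step 12 would give 4-{(1R,3Z)-1-[(tert-butyldimethylsilyl)oxy]-4-(hydroxymethyl)-6-[(4aS,8aS)-2,5,5,8a-tetramethyl-3,4,4a,5,6,7,8,8a-octahydronaphthalen-1-yl]hex-3-en-1-yl}furan-2(5H)-one F7. HF·pyridine (THF, 0 °C) removes the silyl group and comes back to the route at 27.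

3. Step 7. What may go wrong: slow oxidative addition and transmetalation at the tetrasubstituted triflate flanked by the quaternary C10, so that triflate hydrolysis or reduction wins over coupling. Fallback: carbonyl addition and dehydration instead of cross-coupling; it sets out from 10. CH2=CHMgBr with CeCl3 (THF, −78 → 0 °C) would give (4aS,8aS)-1-ethenyl-2,5,5,8a-tetramethyldecahydronaphthalen-1-ol F8. Dehydration (POCl3, pyridine, 60 °C), which can only eliminate towards C8 because C10 is quaternary, comes back to the route at 13.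

**Further compounds**
F1 | step 4 | (5S,6S)-6-ethenyl-2,6-dimethyl-5-(prop-1-en-2-yl)cyclohex-2-en-1-one | O=C1C(C)=CC[C@@H](C(C)=C)[C@]1(C)C=C
F2 | step 4 | (5R,6S)-5-(2-bromopropan-2-yl)-6-ethenyl-2,6-dimethylcyclohex-2-en-1-one | O=C1C(C)=CC[C@@H](C(C)(C)Br)[C@]1(C)C=C
F3 | step 4 | (5S,6S)-6-ethenyl-2,6-dimethyl-5-(2-methylpent-4-en-2-yl)cyclohex-2-en-1-one | O=C1C(C)=CC[C@@H](C(C)(C)CC=C)[C@]1(C)C=C
F4 | step 15 | (2E,5R)-2-bromo-5-[(tert-butyldimethylsilyl)oxy]-5-(furan-3-yl)pent-2-en-1-ol | OC/C(Br)=C\C[C@@H](O[Si](C)(C)C(C)(C)C)c1ccoc1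
F5 | step 15 | 4-{(1R,3E)-4-bromo-1-[(tert-butyldimethylsilyl)oxy]-5-hydroxypent-3-en-1-yl}-5-hydroxyfuran-2(5H)-one | OC/C(Br)=C\C[C@@H](O[Si](C)(C)C(C)(C)C)C1=CC(=O)OC1O
F6 | step 15 | 4-{(1R,3E)-4-bromo-1-[(tert-butyldimethylsilyl)oxy]-5-hydroxypent-3-en-1-yl}furan-2(5H)-one | OC/C(Br)=C\C[C@@H](O[Si](C)(C)C(C)(C)C)C1=CC(=O)OC1
F7 | step 15 | 4-{(1R,3Z)-1-[(tert-butyldimethylsilyl)oxy]-4-(hydroxymethyl)-6-[(4aS,8aS)-2,5,5,8a-tetramethyl-3,4,4a,5,6,7,8,8a-octahydronaphthalen-1-yl]hex-3-en-1-yl}furan-2(5H)-one | CC1=C(CC/C(=C/C[C@@H](O[Si](C)(C)C(C)(C)C)C2=CC(=O)OC2)CO)[C@@]2(C)CCCC(C)(C)[C@@H]2CC1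
F8 | step 7 | (4aS,8aS)-1-ethenyl-2,5,5,8a-tetramethyldecahydronaphthalen-1-ol | C=CC1(O)C(C)CC[C@@H]2[C@]1(C)CCCC2(C)C
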